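In a one-step world with Q frozen at its charge, G is pseudo-first-order, and the depth, ln(1/(1 − fraction of G turned into L)), grows with time and with some power of Q. Depth is what you need for deciding this flask: charge more Q, double the transfer of Q, or leave it.

| flask | G | Q | remark | time | volume of the second phase over the first |
|---|---|---|---|---|---|
| summer | 16 mM | 99 mM | run made earlier |  |  |
| winter | 66 mM | 99 mM | run made earlier |  |  |
| autumn | 33 mM | 150 mM | run made earlier |  |  |
| flask | 33 mM | 99.0 mM |  | 2.5 d | 0.50 |

| summer: time / h | summer: L / % | winter: time / h | winter: L / % | autumn: time / h | autumn: L / % |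
|---|---|---|---|---|---|
| 3.00 | 3.8 | 10.0 | 20.2 | 10.0 | 26.6 |
| 6.00 | 12.6 | 20.0 | 35.3 | 20.0 | 43.6 |
| 15.0 | 31.1 | 25.0 | 38.8 | 25.0 | 52.5 |
| 40.0 | 54.3 | 40.0 | 47.1 | 40.0 | 60.9 |

(standard deviation of a reading: 1 percentage point)

- in the second phase: Q; everything else is in the first
- charges count per volume of the first phase; a concentration in a rate is the amount of a species over the volume of its own phase; every rate counts per litre of the first phase
- the earlier runs hold the two phases in the same ratio of volumes as the flask asked about

- amount of L at 2.5 d, in percent of the G charged
- the change that raises the amount of L at 2.5 d, in percent of the G charged most ("none" if none brings more than 2 percentage points) (zeta / delta / none)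
- amount of L at 2.5 d, in percent of the G charged, after zeta

- zeta: doubling the amount of Q, all else as stated
- delta: doubling the transfer coefficient of Q, all else as stated

At 40.0 h the summer run reads depth 0.783 and the winter run 0.637. They bracket the flask's G at the flask's Q, so take their mean, 0.710. The autumn run, with the flask's G but Q 150 mM, reads 0.939. The logarithm of the depth ratio over that of the Q ratio gives 0.673. This is the Q leverage, the power with which depth follows Q at fixed time and fixed charge of G, a reading that carries the scatter of 1 percentage point. Doubling Q then multiplies depth by 1.59.

Late in the summer and winter runs, depth climbs on average 0.0132 h⁻¹. Carried on at that slope, your estimate for the flask is depth 0.975 at 2.5 d, which is L 62.3 %, and with doubled Q, by the leverage, L 78.9 %. The summer depth, drawn back through its first two readings, meets zero at 1.79 h, a reading; your assumption is that this lag is the time Q takes to cross, so that doubled transfer halves it. Halving that lag buys an estimated 0.45 points, less than the 2 points that counts, against an estimated 17 points from doubled Q, so you double Q.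

The forecast says 60 %, zeta and 80 %, with “Doubling Q multiplies this by about 1.8–1.9”; your factor differs, 1.59, but the choice is the same.

The flask gives 59.8 %, and 75.0 % after zeta, while delta changes L by −0.073 points.

    Z ⇌ Q, rate k1*([Z] - [Q]/K1) per volume of the first phase (partition coefficient = 2.40, kL = 0.00420 min⁻¹)
    G + Z → L (k = 0.0230 L mol⁻¹ min⁻¹)
    2 Z → D (k = 0.0220 L mol⁻¹ min⁻¹)
    G ⇌ E (K = 0.610, k = 0.0120 min⁻¹)

The flask's depth is 0.911, and multiplied by the leverage factor 1.59 this reckons to L 76.5 % for doubled Q, beside the 75.0 % that the doubled flask holds. Take now a second flask, charged with Q 80.6 mM: the leverage scales the depth to 0.794, which reckons to L 54.8 %, and the simulated flask at that charge stands 5 points below 59.8 %.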